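**Plan**
- Cuts: C8–C9 (acyl–vinyl bond; thiol ester + vinylstannane), C11=C12 and C11'=C12' (Wittig), C9'=C10' (Horner–Wadsworth–Emmons). Pieces: a C11 thiol ester carrying the hydroxylated cyclohexene end, a C4 stannyl lactol (C9, C10, C11, C19), the C10 dialdehyde and a C15 salt from (R)-α-ionone.
- The hydroxylated 1,1,5-trimethylcyclohexene ring (C1–C6) is not built as a six-membered ring. Its homoallylic alcohol array C3(OH)–C4H2–C5(CH3)=C6 is the retron of a cyclopropylcarbinyl-to-homoallyl rearrangement. It is traced back to a 2-allyl-1,3,3-trimethylbicyclo[3.1.0]hexan-2-ol: a cyclopentane (C1, C2, C3, C5, C6) with C4 as the fused cyclopropane methylene.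
- Forward, ring: 2-methylcyclopentenone → geminal dimethylation → reduction, cyclopropanation, oxidation, allylation → acid/water ring expansion (five → six) → allyl group cut down to the C8 thiol ester.
- Forward, chain: α-ionone → C15 salt → + C10 dialdehyde → C25 salt → + lactol (C11=C12) → C29 vinylstannane; the C8–C9 bond is made last, then both silyl ethers are removed.
- Stereochemistry: C3 from the ring-fusion CH of the bicycle (CBS reduction, hydroxyl-directed cyclopropanation, inversion during ring expansion); C6' from (R)-α-ionone; C3' from a CBS reduction; 9,10 geometry from the butenolide ring; other alkenes from E-selective olefinations and a final equilibration.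

Key step: step 6

Remark: (R)-α-ionone, 4-bromofuran-2(5H)-one and (2E,4E,6E)-2,7-dimethylocta-2,4,6-trienedial are taken as purchasable, and in the CBS reduction of step 13 the alkenyl flank of the enone is assumed to act as the large group.

**Route**

Step 1
Reactants: 1 2-methylcyclopent-2-en-1-one
Product: 3 2,5,5-trimethylcyclopent-2-en-1-one, via 2,5-dimethylcyclopent-2-en-1-one 2 (not isolated)
Conditions: LiN(iPr)2, THF, −78 °C, then MeI; recool, second portion of LiN(iPr)2, then MeI, −78 °C → rt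
Reagents that add atoms: iodomethane CI
Why: Kinetic deprotonation of the cross-conjugated enone at C5 and methylation, run twice in one flask, should install the geminal dimethyl group because C5 is the only alpha-prime position (sequential enolate alkylation).

Step 2
Reactants: 3 2,5,5-trimethylcyclopent-2-en-1-one
Product: 4 (1R)-2,5,5-trimethylcyclopent-2-en-1-ol
Conditions: 1-methyl-3,3-diphenyltetrahydro-1H,3H-pyrrolo[1,2-c][1,3,2]oxazaborole (Me-CBS, 20 mol %) in the antipode that leads to (1R)-4, catecholborane, toluene, −78 °C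
Reagents that add atoms: none
Why: Corey–Bakshi–Shibata reduction should deliver hydride to one carbonyl face, which sets the (R)-carbinol that steers the next step.

Step 3
Reactants: 4 (1R)-2,5,5-trimethylcyclopent-2-en-1-ol
Product: 5 (1S,2R,5S)-1,3,3-trimethylbicyclo[3.1.0]hexan-2-ol
Conditions: Et2Zn, CH2I2, CH2Cl2, 0 °C → rt
Reagents that add atoms: diiodomethane ICI
Why: Hydroxyl-directed Simmons–Smith cyclopropanation (Furukawa reagent) delivers the methylene to the alkene face cis to the zinc alkoxide, so the carbinol configuration sets both ring-fusion carbons as (1S,5S).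

Step 4
Reactants: 5 (1S,2R,5S)-1,3,3-trimethylbicyclo[3.1.0]hexan-2-ol
Product: 6 (1S,5S)-1,3,3-trimethylbicyclo[3.1.0]hexan-2-one
Conditions: Dess–Martin periodinane, NaHCO3, CH2Cl2, 0 °C → rt
Reagents that add atoms: none
Why: Dess–Martin oxidation of the secondary cyclopropylcarbinol gives the non-enolisable ketone without touching the cyclopropane; the directing carbinol stereocenter is no longer needed.

Step 5
Reactants: 6 (1S,5S)-1,3,3-trimethylbicyclo[3.1.0]hexan-2-one
Product: 7 (1S,2R,5S)-1,3,3-trimethyl-2-(prop-2-en-1-yl)bicyclo[3.1.0]hexan-2-ol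
Conditions: CH2=CHCH2MgBr, Et2O/THF, 0 °C
Reagents that add atoms: allylmagnesium bromide C=CC[Mg]Br
Why: Grignard 1,2-addition of the allyl reagent through a six-membered transition state tolerates the doubly neopentyl, non-enolisable ketone and should enter anti to the cyclopropane methylene; either C2 epimer is productive because C2 is ionised in the next step.

Step 6
Reactants: 7 (1S,2R,5S)-1,3,3-trimethyl-2-(prop-2-en-1-yl)bicyclo[3.1.0]hexan-2-ol
Product: 9 (1R)-3,5,5-trimethyl-4-(prop-2-en-1-yl)cyclohex-3-en-1-ol, via cyclopropylcarbinyl cation 8 (not isolated)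
Conditions: HClO4 (cat., dilute), acetone/H2O, 0 °C → rt, short reaction time
Reagents that add atoms: water O
Why: Protonation and loss of water from the tertiary carbinol gives cyclopropylcarbinyl cation 8, whose charge is shared with the ring-fusion bond (C1–C5 of the bicycle); water attacks the ring-fusion CH from the side opposite to that bond as it breaks, so the cyclopropane methylene is taken into the carbocycle and the tetrasubstituted alkene appears between the methyl-bearing and the allyl-bearing carbons (C5=C6 of the carotenoid). The closest known reaction type is the cyclopropylcarbinyl-to-homoallyl rearrangement of bicyclo[3.1.0]hexan-2-yl systems, as in the conversion of sabinene hydrate into terpinen-4-ol and of 3,5-cyclosteroid 6-carbinols into 3β-hydroxy-Δ5-steroids. No ring is closed by a new bond: the six-membered ring arises by scission of the bond shared by the cyclopropane and the cyclopentane, a ring expansion by one carbon. The single new stereocenter, the carbinol carbon (C3 of the carotenoid), is controlled by the configuration of the ring-fusion CH of 7, which is inverted by backside entry of water, so the (1S,5S) bicycle should give the (R)-alcohol. The step needs cleavage of the internal and not the peripheral cyclopropane bond, and capture by water before proton loss or hydride shift. The first is secured because only the internal bond puts charge on a secondary carbon and leads to an unstrained cyclohexene with a tetrasubstituted double bond; the second by dilute acid in a large excess of water at low temperature.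

Step 7
Reactants: 9 (1R)-3,5,5-trimethyl-4-(prop-2-en-1-yl)cyclohex-3-en-1-ol
Product: 10 tert-butyl(dimethyl){[(1R)-3,5,5-trimethyl-4-(prop-2-en-1-yl)cyclohex-3-en-1-yl]oxy}silane
Conditions: TBSCl, imidazole, DMF, rt
Reagents that add atoms: tert-butyl(chloro)dimethylsilane CC(C)(C)[Si](C)(C)Cl
Why: Imidazole-promoted silylation protects the secondary alcohol for the oxidations and the acyl coupling.

Step 8
Reactants: 10 tert-butyl(dimethyl){[(1R)-3,5,5-trimethyl-4-(prop-2-en-1-yl)cyclohex-3-en-1-yl]oxy}silane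
Product: 12 2-[(4R)-4-{[tert-butyl(dimethyl)silyl]oxy}-2,6,6-trimethylcyclohex-1-en-1-yl]acetaldehyde, via vicinal diol 11 (not isolated)
Conditions: OsO4 (cat.), NaIO4, 2,6-lutidine, 1,4-dioxane/H2O, rt
Reagents that add atoms: osmium tetroxide O=[Os](=O)(=O)=O (catalytic oxygen carrier); sodium periodate [Na+].[O-]I(=O)(=O)=O
Why: Lemieux–Johnson cleavage: OsO4 should dihydroxylate the monosubstituted terminal alkene much faster than the hindered tetrasubstituted ring alkene, and periodate cuts the diol to the C8 aldehyde.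

Step 9
Reactants: 12 2-[(4R)-4-{[tert-butyl(dimethyl)silyl]oxy}-2,6,6-trimethylcyclohex-1-en-1-yl]acetaldehyde
Product: 13 2-[(4R)-4-{[tert-butyl(dimethyl)silyl]oxy}-2,6,6-trimethylcyclohex-1-en-1-yl]acetic acid
Conditions: NaClO2, NaH2PO4, 2-methylbut-2-ene (large excess), t-BuOH/H2O, 0 °C → rt
Reagents that add atoms: sodium chlorite [Na+].[O-]Cl=O
Why: Pinnick oxidation converts the aldehyde to the acid under buffered conditions that should leave the beta,gamma double bond in place, the scavenger removing hypochlorous acid before it reaches the ring alkene.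

Step 10
Reactants: 13 2-[(4R)-4-{[tert-butyl(dimethyl)silyl]oxy}-2,6,6-trimethylcyclohex-1-en-1-yl]acetic acid
Product: 14 S-phenyl 2-[(4R)-4-{[tert-butyl(dimethyl)silyl]oxy}-2,6,6-trimethylcyclohex-1-en-1-yl]ethanethioate
Conditions: PhSH, EDC·HCl, DMAP (cat.), CH2Cl2, 0 °C → rt
Reagents that add atoms: benzenethiol Sc1ccccc1
Why: Carbodiimide-mediated thioesterification (Steglich type) gives the thiol ester needed for a base-free ketone synthesis.

Step 11
Reactants: 15 (R)-α-ionone
Product: 16 ethyl (2E,4E)-3-methyl-5-[(1R)-2,6,6-trimethylcyclohex-2-en-1-yl]penta-2,4-dienoate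
Conditions: (EtO)2P(O)CH2CO2Et, NaH, THF, 0 °C → rt; the 2Z isomer is removed by chromatography
Reagents that add atoms: triethyl phosphonoacetate CCOC(=O)CP(=O)(OCC)OCC
Why: Horner–Wadsworth–Emmons olefination of the methyl ketone with the stabilised phosphonate should give mainly the 2E dienoate and adds C10' and C11'.

Step 12
Reactants: 16 ethyl (2E,4E)-3-methyl-5-[(1R)-2,6,6-trimethylcyclohex-2-en-1-yl]penta-2,4-dienoate
Product: 17 ethyl (2E,4E)-3-methyl-5-[(1R)-2,6,6-trimethyl-4-oxocyclohex-2-en-1-yl]penta-2,4-dienoate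
Conditions: Mn(OAc)3·2H2O (cat.), t-BuOOH in decane, 3 Å molecular sieves, EtOAc, rt
Reagents that add atoms: tert-butyl hydroperoxide CC(C)(C)OO
Why: Radical allylic oxidation with the peroxide converts the only ring allylic methylene (C3') into the enone, and the neutral medium should leave the gamma stereocenter C6' untouched.

Step 13
Reactants: 17 ethyl (2E,4E)-3-methyl-5-[(1R)-2,6,6-trimethyl-4-oxocyclohex-2-en-1-yl]penta-2,4-dienoate
Product: 18 ethyl (2E,4E)-5-[(1R,4R)-4-hydroxy-2,6,6-trimethylcyclohex-2-en-1-yl]-3-methylpenta-2,4-dienoate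
Conditions: (S)-Me-CBS (20 mol %), catecholborane, toluene, −78 °C
Reagents that add atoms: none
Why: Corey–Bakshi–Shibata 1,2-reduction of the ring enone under catalyst control, the alkenyl flank acting as the large group, should set (3'R); the ester is inert to catecholborane at this temperature.

Step 14
Reactants: 18 ethyl (2E,4E)-5-[(1R,4R)-4-hydroxy-2,6,6-trimethylcyclohex-2-en-1-yl]-3-methylpenta-2,4-dienoate
Product: 19 ethyl (2E,4E)-5-[(1R,4R)-4-{[tert-butyl(dimethyl)silyl]oxy}-2,6,6-trimethylcyclohex-2-en-1-yl]-3-methylpenta-2,4-dienoate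
Conditions: TBSCl, imidazole, DMF, rt
Reagents that add atoms: tert-butyl(chloro)dimethylsilane CC(C)(C)[Si](C)(C)Cl
Why: Silylation makes the ring allylic oxygen less prone to ionisation in the acidic salt formations that follow.

Step 15
Reactants: 19 ethyl (2E,4E)-5-[(1R,4R)-4-{[tert-butyl(dimethyl)silyl]oxy}-2,6,6-trimethylcyclohex-2-en-1-yl]-3-methylpenta-2,4-dienoate
Product: 20 (2E,4E)-5-[(1R,4R)-4-{[tert-butyl(dimethyl)silyl]oxy}-2,6,6-trimethylcyclohex-2-en-1-yl]-3-methylpenta-2,4-dien-1-ol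
Conditions: i-Bu2AlH (2.2 equiv), CH2Cl2, −78 °C
Reagents that add atoms: none
Why: Hydride reduction of the conjugated ester with i-Bu2AlH gives the dienylic alcohol without conjugate reduction.

Step 16
Reactants: 20 (2E,4E)-5-[(1R,4R)-4-{[tert-butyl(dimethyl)silyl]oxy}-2,6,6-trimethylcyclohex-2-en-1-yl]-3-methylpenta-2,4-dien-1-ol
Product: 21 {(2E,4E)-5-[(1R,4R)-4-{[tert-butyl(dimethyl)silyl]oxy}-2,6,6-trimethylcyclohex-2-en-1-yl]-3-methylpenta-2,4-dien-1-yl}triphenylphosphonium bromide
Conditions: PPh3·HBr, CH2Cl2/MeOH, 0 °C → rt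
Reagents that add atoms: triphenylphosphine hydrobromide [Br-].c1ccc(cc1)[PH+](c1ccccc1)c1ccccc1
Why: Substitution of the protonated dienylic alcohol by triphenylphosphine is the classical way to polyenyl Wittig salts; the primary dienylic position ionises far more readily than the silylated ring oxygen.

Step 17
Reactants: 21 the C15 phosphonium bromide; 22 (2E,4E,6E)-2,7-dimethylocta-2,4,6-trienedial (excess, recovered)
Product: 24 (2E,4E,6E,8E,10E,12E)-13-[(1R,4R)-4-{[tert-butyl(dimethyl)silyl]oxy}-2,6,6-trimethylcyclohex-2-en-1-yl]-2,7,11-trimethyltrideca-2,4,6,8,10,12-hexaenal, via C15 phosphorus ylide 23 (not isolated)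
Conditions: NaOMe, MeOH/CH2Cl2, 0 °C → rt, dark; then I2 (cat.), CH2Cl2, ambient light to equilibrate the new double bond
Reagents that add atoms: none
Why: Wittig olefination of one aldehyde group of the excess dialdehyde forms C11'=C12', and iodine-catalysed equilibration should converge the semistabilised-ylide E/Z mixture on the E isomer.

Step 18
Reactants: 24 the C25 aldehyde
Product: 25 (2E,4E,6E,8E,10E,12E)-13-[(1R,4R)-4-{[tert-butyl(dimethyl)silyl]oxy}-2,6,6-trimethylcyclohex-2-en-1-yl]-2,7,11-trimethyltrideca-2,4,6,8,10,12-hexaen-1-ol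
Conditions: NaBH4, MeOH/THF, 0 °C
Reagents that add atoms: none
Why: Borohydride 1,2-reduction of the polyenal gives the primary polyenylic alcohol.

Step 19
Reactants: 25 the C25 alcohol
Product: 26 {(2E,4E,6E,8E,10E,12E)-13-[(1R,4R)-4-{[tert-butyl(dimethyl)silyl]oxy}-2,6,6-trimethylcyclohex-2-en-1-yl]-2,7,11-trimethyltrideca-2,4,6,8,10,12-hexaen-1-yl}triphenylphosphonium bromide
Conditions: PPh3·HBr, CH2Cl2, 0 °C, dark
Reagents that add atoms: triphenylphosphine hydrobromide [Br-].c1ccc(cc1)[PH+](c1ccccc1)c1ccccc1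
Why: Same salt formation as step 16, here on a more easily ionised polyenylic alcohol, so that C12 becomes the nucleophilic partner.

Step 20
Reactants: 27 4-bromofuran-2(5H)-one
Product: 28 4-(tributylstannyl)furan-2(5H)-one
Conditions: (Bu3Sn)2, Pd(PPh3)4 (zerovalent palladium, cat.), toluene, 100 °C
Reagents that add atoms: hexabutylditin CCCC[Sn](CCCC)(CCCC)[Sn](CCCC)(CCCC)CCCC
Why: Palladium-catalysed stannylation of the beta-bromo enoate with the ditin (oxidative addition, tin–tin transmetalation, reductive elimination) puts tin exactly where the bromine was, on the future C9.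

Step 21
Reactants: 28 4-(tributylstannyl)furan-2(5H)-one
Product: 29 4-(tributylstannyl)-2,5-dihydrofuran-2-ol
Conditions: i-Bu2AlH (1.1 equiv), CH2Cl2, −78 °C; neutral work-up with aq. KNaC4H4O6; used crude
Reagents that add atoms: none
Why: Half-reduction of the lactone to the lactol at low temperature masks C11 as an aldehyde while the ring holds C19 and C11 cis on the C9=C10 double bond.

Step 22
Reactants: 26 the C25 phosphonium bromide; 29 4-(tributylstannyl)-2,5-dihydrofuran-2-ol
Product: 31 (2E,4E,6E,8E,10E,12E,14E,16E)-17-[(1R,4R)-4-{[tert-butyl(dimethyl)silyl]oxy}-2,6,6-trimethylcyclohex-2-en-1-yl]-6,11,15-trimethyl-2-(tributylstannyl)heptadeca-2,4,6,8,10,12,14,16-octaen-1-ol, via C25 phosphorus ylide 30 (not isolated)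
Conditions: NaN(SiMe3)2 (one equiv for the salt, one for the lactol), THF, −78 → 0 °C, dark; chromatography on Et3N-deactivated silica
Reagents that add atoms: none
Why: Wittig olefination of the lactol through its open hydroxy-enal form makes C11=C12, keeps the ring-derived 9,10 geometry (tin trans to C11) and releases C19–OH without a protecting group; any 11Z isomer is equilibrated after the last step.

Step 23
Reactants: 14 the S-phenyl thiol ester; 31 the C29 vinylstannane
Product: 32 (3R,3'R,6'R)-3,3'-bis{[tert-butyl(dimethyl)silyl]oxy}-19-hydroxy-7,8-dihydro-β,ε-caroten-8-one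
Conditions: Pd2(dba)3 (zerovalent palladium, 5 mol %), tri(2-furyl)phosphine, CuOP(O)Ph2 (monovalent copper diphenylphosphinate, 1.5 equiv), THF, rt → 40 °C, argon, dark
Reagents that add atoms: none
Why: Liebeskind–Srogl ketone synthesis joins the thiol ester and the vinylstannane with retention at C9 under neutral conditions, so the base-sensitive beta,gamma-unsaturated C8 ketone is formed directly at its final oxidation level.

Step 24
Reactants: 32 the bis-silyl ether
Product: 33 (3R,3'R,6'R)-3,3',19-trihydroxy-7,8-dihydro-β,ε-caroten-8-one (target)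
Conditions: HF·pyridine, excess pyridine, THF, 0 °C → rt, dark; then EtOH, 60 °C, argon, to equilibrate residual Z isomers
Reagents that add atoms: none
Why: Buffered fluoride desilylation frees both ring hydroxyls without the strong acid or base that would ionise the allylic C3'–OH or move the C5=C6 double bond into conjugation, and gentle heating should return Z isomers to the all-E polyene.

**Compound list**
1 | 2-methylcyclopent-2-en-1-one | CC1=CCCC1=O | starting material
2 | 2,5-dimethylcyclopent-2-en-1-one (racemic, not isolated) | CC1=CCC(C)C1=O | intermediate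
3 | 2,5,5-trimethylcyclopent-2-en-1-one | CC1=CCC(C)(C)C1=O | intermediate
4 | (1R)-2,5,5-trimethylcyclopent-2-en-1-ol | CC1=CCC(C)(C)[C@H]1O | intermediate
5 | (1S,2R,5S)-1,3,3-trimethylbicyclo[3.1.0]hexan-2-ol | C[C@]12C[C@H]1CC(C)(C)[C@H]2O | intermediate
6 | (1S,5S)-1,3,3-trimethylbicyclo[3.1.0]hexan-2-one | C[C@]12C[C@H]1CC(C)(C)C2=O | intermediate
7 | (1S,2R,5S)-1,3,3-trimethyl-2-(prop-2-en-1-yl)bicyclo[3.1.0]hexan-2-ol | C[C@]12C[C@H]1CC(C)(C)[C@]2(O)CC=C | intermediate
8 | (1R,5S)-1,3,3-trimethyl-2-(prop-2-en-1-yl)bicyclo[3.1.0]hexan-2-ylium, cyclopropylcarbinyl cation (not isolated) | C[C@]12C[C@H]1CC(C)(C)[C+]2CC=C | intermediate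
9 | (1R)-3,5,5-trimethyl-4-(prop-2-en-1-yl)cyclohex-3-en-1-ol | C=CCC1=C(C)C[C@@H](O)CC1(C)C | intermediate
10 | tert-butyl(dimethyl){[(1R)-3,5,5-trimethyl-4-(prop-2-en-1-yl)cyclohex-3-en-1-yl]oxy}silane | C=CCC1=C(C)C[C@@H](O[Si](C)(C)C(C)(C)C)CC1(C)C | intermediate
11 | 3-[(4R)-4-{[tert-butyl(dimethyl)silyl]oxy}-2,6,6-trimethylcyclohex-1-en-1-yl]propane-1,2-diol (both C2 epimers, not isolated) | OCC(O)CC1=C(C)C[C@@H](O[Si](C)(C)C(C)(C)C)CC1(C)C | intermediate
12 | 2-[(4R)-4-{[tert-butyl(dimethyl)silyl]oxy}-2,6,6-trimethylcyclohex-1-en-1-yl]acetaldehyde | O=CCC1=C(C)C[C@@H](O[Si](C)(C)C(C)(C)C)CC1(C)C | intermediate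
13 | 2-[(4R)-4-{[tert-butyl(dimethyl)silyl]oxy}-2,6,6-trimethylcyclohex-1-en-1-yl]acetic acid | OC(=O)CC1=C(C)C[C@@H](O[Si](C)(C)C(C)(C)C)CC1(C)C | intermediate
14 | S-phenyl 2-[(4R)-4-{[tert-butyl(dimethyl)silyl]oxy}-2,6,6-trimethylcyclohex-1-en-1-yl]ethanethioate | O=C(CC1=C(C)C[C@@H](O[Si](C)(C)C(C)(C)C)CC1(C)C)Sc1ccccc1 | intermediate
15 | (R)-α-ionone, (3E)-4-[(1R)-2,6,6-trimethylcyclohex-2-en-1-yl]but-3-en-2-one | CC1=CCCC(C)(C)[C@H]1/C=C/C(C)=O | starting material
16 | ethyl (2E,4E)-3-methyl-5-[(1R)-2,6,6-trimethylcyclohex-2-en-1-yl]penta-2,4-dienoate | CC1=CCCC(C)(C)[C@H]1/C=C/C(C)=C/C(=O)OCC | intermediate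
17 | ethyl (2E,4E)-3-methyl-5-[(1R)-2,6,6-trimethyl-4-oxocyclohex-2-en-1-yl]penta-2,4-dienoate | CC1=CC(=O)CC(C)(C)[C@H]1/C=C/C(C)=C/C(=O)OCC | intermediate
18 | ethyl (2E,4E)-5-[(1R,4R)-4-hydroxy-2,6,6-trimethylcyclohex-2-en-1-yl]-3-methylpenta-2,4-dienoate | CC1=C[C@H](O)CC(C)(C)[C@H]1/C=C/C(C)=C/C(=O)OCC | intermediate
19 | ethyl (2E,4E)-5-[(1R,4R)-4-{[tert-butyl(dimethyl)silyl]oxy}-2,6,6-trimethylcyclohex-2-en-1-yl]-3-methylpenta-2,4-dienoate | CC1=C[C@H](O[Si](C)(C)C(C)(C)C)CC(C)(C)[C@H]1/C=C/C(C)=C/C(=O)OCC | intermediate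
20 | (2E,4E)-5-[(1R,4R)-4-{[tert-butyl(dimethyl)silyl]oxy}-2,6,6-trimethylcyclohex-2-en-1-yl]-3-methylpenta-2,4-dien-1-ol | CC1=C[C@H](O[Si](C)(C)C(C)(C)C)CC(C)(C)[C@H]1/C=C/C(C)=C/CO | intermediate
21 | {(2E,4E)-5-[(1R,4R)-4-{[tert-butyl(dimethyl)silyl]oxy}-2,6,6-trimethylcyclohex-2-en-1-yl]-3-methylpenta-2,4-dien-1-yl}triphenylphosphonium bromide | CC1=C[C@H](O[Si](C)(C)C(C)(C)C)CC(C)(C)[C@H]1/C=C/C(C)=C/C[P+](c1ccccc1)(c1ccccc1)c1ccccc1.[Br-] | intermediate
22 | (2E,4E,6E)-2,7-dimethylocta-2,4,6-trienedial | O=C/C(C)=C/C=C/C=C(C)/C=O | starting material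
23 | C15 phosphorus ylide from 21 (not isolated) | CC1=C[C@H](O[Si](C)(C)C(C)(C)C)CC(C)(C)[C@H]1/C=C/C(C)=C/C=P(c1ccccc1)(c1ccccc1)c1ccccc1 | intermediate
24 | (2E,4E,6E,8E,10E,12E)-13-[(1R,4R)-4-{[tert-butyl(dimethyl)silyl]oxy}-2,6,6-trimethylcyclohex-2-en-1-yl]-2,7,11-trimethyltrideca-2,4,6,8,10,12-hexaenal | CC1=C[C@H](O[Si](C)(C)C(C)(C)C)CC(C)(C)[C@H]1/C=C/C(C)=C/C=C/C(C)=C/C=C/C=C(C)/C=O | intermediate
25 | (2E,4E,6E,8E,10E,12E)-13-[(1R,4R)-4-{[tert-butyl(dimethyl)silyl]oxy}-2,6,6-trimethylcyclohex-2-en-1-yl]-2,7,11-trimethyltrideca-2,4,6,8,10,12-hexaen-1-ol | CC1=C[C@H](O[Si](C)(C)C(C)(C)C)CC(C)(C)[C@H]1/C=C/C(C)=C/C=C/C(C)=C/C=C/C=C(C)/CO | intermediate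
26 | {(2E,4E,6E,8E,10E,12E)-13-[(1R,4R)-4-{[tert-butyl(dimethyl)silyl]oxy}-2,6,6-trimethylcyclohex-2-en-1-yl]-2,7,11-trimethyltrideca-2,4,6,8,10,12-hexaen-1-yl}triphenylphosphonium bromide | CC1=C[C@H](O[Si](C)(C)C(C)(C)C)CC(C)(C)[C@H]1/C=C/C(C)=C/C=C/C(C)=C/C=C/C=C(C)/C[P+](c1ccccc1)(c1ccccc1)c1ccccc1.[Br-] | intermediate
27 | 4-bromofuran-2(5H)-one | O=C1C=C(Br)CO1 | starting material
28 | 4-(tributylstannyl)furan-2(5H)-one | O=C1C=C([Sn](CCCC)(CCCC)CCCC)CO1 | intermediate
29 | 4-(tributylstannyl)-2,5-dihydrofuran-2-ol (racemic lactol) | OC1C=C([Sn](CCCC)(CCCC)CCCC)CO1 | intermediate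
30 | C25 phosphorus ylide from 26 (not isolated) | CC1=C[C@H](O[Si](C)(C)C(C)(C)C)CC(C)(C)[C@H]1/C=C/C(C)=C/C=C/C(C)=C/C=C/C=C(C)/C=P(c1ccccc1)(c1ccccc1)c1ccccc1 | intermediate
31 | (2E,4E,6E,8E,10E,12E,14E,16E)-17-[(1R,4R)-4-{[tert-butyl(dimethyl)silyl]oxy}-2,6,6-trimethylcyclohex-2-en-1-yl]-6,11,15-trimethyl-2-(tributylstannyl)heptadeca-2,4,6,8,10,12,14,16-octaen-1-ol | CC1=C[C@H](O[Si](C)(C)C(C)(C)C)CC(C)(C)[C@H]1/C=C/C(C)=C/C=C/C(C)=C/C=C/C=C(C)/C=C/C=C(\CO)[Sn](CCCC)(CCCC)CCCC | intermediate
32 | (3R,3'R,6'R)-3,3'-bis{[tert-butyl(dimethyl)silyl]oxy}-19-hydroxy-7,8-dihydro-β,ε-caroten-8-one | CC1=C[C@H](O[Si](C)(C)C(C)(C)C)CC(C)(C)[C@H]1/C=C/C(C)=C/C=C/C(C)=C/C=C/C=C(C)/C=C/C=C(\CO)C(=O)CC1=C(C)C[C@@H](O[Si](C)(C)C(C)(C)C)CC1(C)C | intermediate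
33 | (3R,3'R,6'R)-3,3',19-trihydroxy-7,8-dihydro-β,ε-caroten-8-one | CC1=C[C@H](O)CC(C)(C)[C@H]1/C=C/C(C)=C/C=C/C(C)=C/C=C/C=C(C)/C=C/C=C(\CO)C(=O)CC1=C(C)C[C@@H](O)CC1(C)C | target

**Count**
Total steps: 24. Longest linear sequence: 12 steps (steps 11–19, then 22–24; the sequence 1–10, then 23–24 is equally long).

**Steps most likely to fail and fallbacks**

Step 6. The peripheral cyclopropane bond may break in place of the ring-fusion bond, the cation may lose a proton to dienes, or a free secondary cation may let the carbinol configuration leak. The fallback triggers the same skeletal change with an electrophile on an alkene, without strong acid. It sets out from 6: Wittig methylenation (Ph3PCH3Br, KOtBu, toluene, 90 °C) should give (1S,5S)-1,3,3-trimethyl-2-methylidenebicyclo[3.1.0]hexane F1. N-Bromosuccinimide in buffered aqueous acetone at −20 °C should then add bromine to the exocyclic carbon while water enters the ring-fusion CH with inversion, giving (1R)-4-(bromomethyl)-3,5,5-trimethylcyclohex-3-en-1-ol F2. Silylation (TBSCl, imidazole) gives {[(1R)-4-(bromomethyl)-3,5,5-trimethylcyclohex-3-en-1-yl]oxy}(tert-butyl)dimethylsilane F3, and copper-catalysed coupling with CH2=CHMgBr (CuI cat., THF, −30 °C) at the primary allylic carbon returns to the route at 10.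

Step 2. Facial discrimination may be poor because both flanks of the ketone are fully substituted. The fallback drops asymmetric reduction for cyclopropanation of the racemate and resolution. It sets out from 3: Corey–Chaykovsky cyclopropanation (Me3S(O)I, NaH, DMSO) should give racemic 1,3,3-trimethylbicyclo[3.1.0]hexan-2-one F4 in one step. Preparative chromatography on a chiral stationary phase then delivers the (1S,5S) enantiomer, which is compound 6, where the route is rejoined.

Step 21. The lactol may lose water and aromatise to a furan during work-up, or open too sluggishly for the Wittig step. The fallback uses an open-chain, silylated aldehyde in its place. It sets out from 28: aminolysis with Me(MeO)NH·HCl/AlMe3 should give (2E)-4-hydroxy-N-methoxy-N-methyl-3-(tributylstannyl)but-2-enamide F5. Immediate silylation (TBSOTf, 2,6-lutidine) gives (2E)-4-{[tert-butyl(dimethyl)silyl]oxy}-N-methoxy-N-methyl-3-(tributylstannyl)but-2-enamide F6, and i-Bu2AlH at −78 °C gives (2E)-4-{[tert-butyl(dimethyl)silyl]oxy}-3-(tributylstannyl)but-2-enal F7. Wittig reaction with ylide 30 (from 26) gives the 1-O-silyl ether of 31 F8. Coupling with 14 under the conditions of step 23 gives (3R,3'R,6'R)-3,3',19-tris{[tert-butyl(dimethyl)silyl]oxy}-7,8-dihydro-β,ε-caroten-8-one F9, and HF·pyridine removes all three silyl groups to rejoin the route at 33.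

**Further compounds**
F1 | step 6 | (1S,5S)-1,3,3-trimethyl-2-methylidenebicyclo[3.1.0]hexane | C[C@]12C[C@H]1CC(C)(C)C2=C
F2 | step 6 | (1R)-4-(bromomethyl)-3,5,5-trimethylcyclohex-3-en-1-ol | BrCC1=C(C)C[C@@H](O)CC1(C)C
F3 | step 6 | {[(1R)-4-(bromomethyl)-3,5,5-trimethylcyclohex-3-en-1-yl]oxy}(tert-butyl)dimethylsilane | BrCC1=C(C)C[C@@H](O[Si](C)(C)C(C)(C)C)CC1(C)C
F4 | step 2 | racemic 1,3,3-trimethylbicyclo[3.1.0]hexan-2-one | CC12CC1CC(C)(C)C2=O
F5 | step 21 | (2E)-4-hydroxy-N-methoxy-N-methyl-3-(tributylstannyl)but-2-enamide | CON(C)C(=O)/C=C(\CO)[Sn](CCCC)(CCCC)CCCC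
F6 | step 21 | (2E)-4-{[tert-butyl(dimethyl)silyl]oxy}-N-methoxy-N-methyl-3-(tributylstannyl)but-2-enamide | CON(C)C(=O)/C=C(\CO[Si](C)(C)C(C)(C)C)[Sn](CCCC)(CCCC)CCCC
F7 | step 21 | (2E)-4-{[tert-butyl(dimethyl)silyl]oxy}-3-(tributylstannyl)but-2-enal | O=C/C=C(\CO[Si](C)(C)C(C)(C)C)[Sn](CCCC)(CCCC)CCCC
F8 | step 21 | 1-O-[tert-butyl(dimethyl)silyl] ether of 31 | CC1=C[C@H](O[Si](C)(C)C(C)(C)C)CC(C)(C)[C@H]1/C=C/C(C)=C/C=C/C(C)=C/C=C/C=C(C)/C=C/C=C(\CO[Si](C)(C)C(C)(C)C)[Sn](CCCC)(CCCC)CCCC
F9 | step 21 | (3R,3'R,6'R)-3,3',19-tris{[tert-butyl(dimethyl)silyl]oxy}-7,8-dihydro-β,ε-caroten-8-one | CC1=C[C@H](O[Si](C)(C)C(C)(C)C)CC(C)(C)[C@H]1/C=C/C(C)=C/C=C/C(C)=C/C=C/C=C(C)/C=C/C=C(\CO[Si](C)(C)C(C)(C)C)C(=O)CC1=C(C)C[C@@H](O[Si](C)(C)C(C)(C)C)CC1(C)C
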